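**Retrosynthetic overview**
- The strategy rests on the enol-lactone bond O1–C5 of the furanone ring (O1, C2=O, C3, C4, C5) with its exocyclic C5=CH–aryl alkene. It is made last, by silver-catalysed 5-exo-dig addition of the C2 carboxylate across the aryl alkyne of a (Z)-2-en-4-ynoic acid; anti addition gives the Z alkene. This is the only ring formed.
- Enynoic acid ⇐ Sonogashira coupling of a (Z)-enol triflate with 2-bromo-4-ethynylphenyl silyl ether. The tert-butyl ester is removed without hydroxide so that the aryl silyl ethers survive.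
- (Z)-Enol triflate ⇐ lithium-chelate-controlled triflation of an α-substituted β-keto ester, itself from aldol addition and oxidation of an enantiopure β-silyloxy ester with 3-bromo-4-silyloxybenzaldehyde.
- Carbinol stereocentre ⇐ asymmetric transfer hydrogenation of the aryl β-keto ester; no bond at that carbon is touched afterwards.
- Fluoride removes the three silyl ethers at the end.

Key step: step 11

Remark: TBS = tert-butyldimethylsilyl; 3,5-dibromo-4-methoxybenzoic acid is taken as a catalogue compound.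
Remark: the carbinol descriptor is R in 7, 8, 10 and 11 and S from 12 onwards only because C2 becomes sp2 and then outranks the aryl group; the spatial arrangement is the same throughout.
Remark: the alkene geometry is fixed by chelate-controlled triflation and the configuration by ketone reduction, rather than by an asymmetric halo-aldol on a 3-aryl ynoate, which is documented only for β-unsubstituted propiolates.

Step 1
Reactants: 1 3-bromo-4-hydroxybenzaldehyde
Product: 2 3-bromo-4-(TBS-oxy)benzaldehyde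
Conditions: TBSCl, imidazole, DMF, rt
Reagents that add atoms: tert-butyldimethylsilyl chloride, CC(C)(C)[Si](C)(C)Cl
Why: Standard silylation of a phenol; the silyl ether is kept on both bromophenol rings until the last step.

Step 2
Reactants: 2 3-bromo-4-(TBS-oxy)benzaldehyde
Product: 3 (2-bromo-4-ethynylphenoxy)(tert-butyl)dimethylsilane
Conditions: TMSCHN2, LDA, THF, −78 °C; then 2, −78 °C → rt; aq. NH4Cl
Reagents that add atoms: (trimethylsilyl)diazomethane, C[Si](C)(C)C=[N+]=[N-]
Why: Colvin rearrangement (one-carbon aldehyde-to-alkyne homologation) under aprotic conditions, which spare the aryl silyl ether that carbonate in methanol would cleave and do not exchange the aryl bromide.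

Step 3
Reactants: 4 3,5-dibromo-4-methoxybenzoic acid
Product: 6 tert-butyl 3-(3,5-dibromo-4-methoxyphenyl)-3-oxopropanoate, via acyl imidazolide 5 (not isolated)
Conditions: CDI, THF, rt; then LiCH2CO2tBu (from tBuOAc and LDA, 2.5 equiv), THF, −78 °C; aq. NH4Cl
Reagents that add atoms: tert-butyl acetate, CC(=O)OC(C)(C)C
Why: Crossed Claisen condensation of a non-enolisable acyl imidazolide with lithium tert-butyl acetate; excess enolate takes up the acidic proton of the β-keto ester, so acylation stops after one addition.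

Step 4
Reactants: 6 tert-butyl 3-(3,5-dibromo-4-methoxyphenyl)-3-oxopropanoate
Product: 7 tert-butyl (3R)-3-(3,5-dibromo-4-methoxyphenyl)-3-hydroxypropanoate
Conditions: RuCl[(R,R)-TsDPEN](p-cymene) (1 mol%), HCO2H/Et3N (5:2), DMF, 40 °C
Reagents that add atoms: none
Why: Noyori asymmetric transfer hydrogenation of an aryl ketone; the (R,R)-TsDPEN ruthenium hydride delivers hydrogen to the face fixed by the aryl–arene CH/π contact, which should set the R carbinol (same sense as acetophenone to (R)-1-phenylethanol, to be confirmed by Mosher analysis), and aryl bromides and the tert-butyl ester are inert.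

Step 5
Reactants: 7 tert-butyl (3R)-3-(3,5-dibromo-4-methoxyphenyl)-3-hydroxypropanoate
Product: 8 tert-butyl (3R)-3-(TBS-oxy)-3-(3,5-dibromo-4-methoxyphenyl)propanoate
Conditions: TBSCl, imidazole, DMF, rt
Reagents that add atoms: tert-butyldimethylsilyl chloride, CC(C)(C)[Si](C)(C)Cl
Why: Standard silylation of a secondary benzylic alcohol; the stereocentre is untouched and the ether blocks retro-aldol and O-sulfonylation later.

Step 6
Reactants: 8 tert-butyl (3R)-3-(TBS-oxy)-3-(3,5-dibromo-4-methoxyphenyl)propanoate; 2 3-bromo-4-(TBS-oxy)benzaldehyde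
Product: 10 tert-butyl (3R)-2-{[3-bromo-4-(TBS-oxy)phenyl](hydroxy)methyl}-3-(TBS-oxy)-3-(3,5-dibromo-4-methoxyphenyl)propanoate (diastereomer mixture at the two new centres), via lithium enolate 9 (not isolated)
Conditions: LDA, THF, −78 °C; then 2, −78 °C; AcOH quench at −78 °C
Reagents that add atoms: none
Why: Aldol addition of a lithium ester enolate to a non-enolisable aryl aldehyde; at −78 °C with a cold quench the β-silyloxy enolate should neither expel silanolate nor allow silyl migration, and the two new stereocentres do not matter because both carbons become sp2 in steps 7 and 8.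

Step 7
Reactants: 10 the aldol adduct
Product: 11 tert-butyl (3R)-2-[3-bromo-4-(TBS-oxy)benzoyl]-3-(TBS-oxy)-3-(3,5-dibromo-4-methoxyphenyl)propanoate (C2 epimers)
Conditions: Dess–Martin periodinane, CH2Cl2, 0 °C → rt
Reagents that add atoms: none
Why: Dess–Martin oxidation of the new benzylic alcohol to the aryl ketone under non-basic conditions, so the β-silyloxy group of the β-keto ester is not eliminated.

Step 8
Reactants: 11 the α-substituted β-keto ester
Product: 13 tert-butyl (2Z)-3-[3-bromo-4-(TBS-oxy)phenyl]-2-[(S)-(TBS-oxy)(3,5-dibromo-4-methoxyphenyl)methyl]-3-(trifluoromethylsulfonyloxy)prop-2-enoate, via lithium enolate 12 (not isolated)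
Conditions: LiN(SiMe3)2, toluene/THF, −78 °C; then Tf2O, −78 → −20 °C
Reagents that add atoms: trifluoromethanesulfonic anhydride, O=S(=O)(OS(=O)(=O)C(F)(F)F)C(F)(F)F
Why: Chelation-controlled enol triflation of a 2-substituted β-keto ester; lithium bridges the enolate oxygen and the ester carbonyl, so O-sulfonylation places OTf cis to CO2tBu (Z) and the aryl group cis to the carbinol carbon, which is the geometry the lactonisation needs, and the carbinol centre is not involved.

Step 9
Reactants: 13 the (Z)-enol triflate; 3 (2-bromo-4-ethynylphenoxy)(tert-butyl)dimethylsilane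
Product: 14 tert-butyl (2Z)-3,5-bis[3-bromo-4-(TBS-oxy)phenyl]-2-[(S)-(TBS-oxy)(3,5-dibromo-4-methoxyphenyl)methyl]pent-2-en-4-ynoate
Conditions: Pd(PPh3)4 (5 mol%), CuI (10 mol%), iPr2NEt, DMF, rt
Reagents that add atoms: none
Why: Sonogashira coupling; zerovalent palladium inserts into the electron-poor alkenyl C–OTf bond much faster than into the four aryl C–Br bonds at room temperature, and the copper acetylide is transferred with retention of alkene geometry.

Step 10
Reactants: 14 the enyne tert-butyl ester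
Product: 16 (2Z)-3,5-bis[3-bromo-4-(TBS-oxy)phenyl]-2-[(S)-(TBS-oxy)(3,5-dibromo-4-methoxyphenyl)methyl]pent-2-en-4-ynoic acid, via trimethylsilyl ester 15 (not isolated)
Conditions: TMSOTf, 2,6-lutidine, CH2Cl2, 0 °C; then pH 7 phosphate buffer
Reagents that add atoms: none
Why: Silyl triflate-mediated dealkylation of a tert-butyl ester (O-silylation, loss of isobutene) followed by hydrolysis of the labile trimethylsilyl ester; no hydroxide is used, so the two aryl silyl ethers that a saponification would strip stay on, and the lutidine-buffered medium should not ionise the benzylic silyl ether.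

Step 11
Reactants: 16 the (Z)-enynoic acid
Product: 17 (5Z)-4-[3-bromo-4-(TBS-oxy)phenyl]-5-{[3-bromo-4-(TBS-oxy)phenyl]methylidene}-3-[(S)-(TBS-oxy)(3,5-dibromo-4-methoxyphenyl)methyl]furan-2(5H)-one
Conditions: Ag2CO3 (10 mol%), DMF, rt, dark
Reagents that add atoms: none
Why: Silver carbonate gives the silver carboxylate and monovalent silver π-activates the alkyne; the carboxylate oxygen attacks alkyne carbon C4 of the acid (ring C5) anti to silver in a 5-exo-dig closure that forms O1–C5 and the butenolide ring (O1, C2, C3, C4, C5), and protodeargentation with retention leaves O1 and the aryl group cis, i.e. the Z benzylidene. The closest known reaction is the silver-catalysed cycloisomerisation of (Z)-2-en-4-ynoic acids, including 3-aryl-5-aryl cases, to (Z)-γ-ylidenebutenolides. No stereocentre is formed; the S carbinol has its silyloxy group held trans to the alkyne, so it neither takes part nor epimerises. The step needs 5-exo over 6-endo closure to the 2-pyranone: the tetrasubstituted Z alkene presses the carboxylate against C5, the carboxylate rather than the free acid is the nucleophile under carbonate, and the ortho-bromo silyloxy aryl group is only a weak donor, so little positive charge should build at the aryl-bearing alkyne carbon.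

Step 12
Reactants: 17 the tris-silyl butenolide
Product: 18 (5Z)-4-(3-bromo-4-hydroxyphenyl)-5-[(3-bromo-4-hydroxyphenyl)methylidene]-3-[(S)-(3,5-dibromo-4-methoxyphenyl)(hydroxy)methyl]furan-2(5H)-one
Conditions: Bu4NF/AcOH (1:1), THF, 0 °C → rt
Reagents that add atoms: none
Why: Fluoride-mediated cleavage of the two aryl and the one benzylic silyl ether; acetic acid buffering keeps the phenols protonated so that the base-sensitive (Z)-enol lactone should neither open nor isomerise, and no bond at the stereocentre is broken.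

**Compound list**
1 | 3-bromo-4-hydroxybenzaldehyde | O=Cc1ccc(O)c(Br)c1 | starting material
2 | 3-bromo-4-(TBS-oxy)benzaldehyde | O=Cc1ccc(O[Si](C)(C)C(C)(C)C)c(Br)c1 | intermediate
3 | (2-bromo-4-ethynylphenoxy)(tert-butyl)dimethylsilane | C#Cc1ccc(O[Si](C)(C)C(C)(C)C)c(Br)c1 | intermediate
4 | 3,5-dibromo-4-methoxybenzoic acid | COc1c(Br)cc(C(=O)O)cc1Br | starting material
5 | (3,5-dibromo-4-methoxyphenyl)(1H-imidazol-1-yl)methanone | COc1c(Br)cc(C(=O)n2ccnc2)cc1Br | intermediate
6 | tert-butyl 3-(3,5-dibromo-4-methoxyphenyl)-3-oxopropanoate | COc1c(Br)cc(C(=O)CC(=O)OC(C)(C)C)cc1Br | intermediate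
7 | tert-butyl (3R)-3-(3,5-dibromo-4-methoxyphenyl)-3-hydroxypropanoate | COc1c(Br)cc([C@H](O)CC(=O)OC(C)(C)C)cc1Br | intermediate
8 | tert-butyl (3R)-3-(TBS-oxy)-3-(3,5-dibromo-4-methoxyphenyl)propanoate | COc1c(Br)cc([C@H](O[Si](C)(C)C(C)(C)C)CC(=O)OC(C)(C)C)cc1Br | intermediate
9 | lithium enolate of 8 | [Li+].COc1c(Br)cc([C@H](O[Si](C)(C)C(C)(C)C)C=C([O-])OC(C)(C)C)cc1Br | intermediate
10 | tert-butyl (3R)-2-{[3-bromo-4-(TBS-oxy)phenyl](hydroxy)methyl}-3-(TBS-oxy)-3-(3,5-dibromo-4-methoxyphenyl)propanoate | COc1c(Br)cc([C@H](O[Si](C)(C)C(C)(C)C)C(C(=O)OC(C)(C)C)C(O)c2ccc(O[Si](C)(C)C(C)(C)C)c(Br)c2)cc1Br | intermediate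
11 | tert-butyl (3R)-2-[3-bromo-4-(TBS-oxy)benzoyl]-3-(TBS-oxy)-3-(3,5-dibromo-4-methoxyphenyl)propanoate | COc1c(Br)cc([C@H](O[Si](C)(C)C(C)(C)C)C(C(=O)OC(C)(C)C)C(=O)c2ccc(O[Si](C)(C)C(C)(C)C)c(Br)c2)cc1Br | intermediate
12 | lithium (Z)-enolate of 11 | [Li+].COc1c(Br)cc([C@H](O[Si](C)(C)C(C)(C)C)/C(C(=O)OC(C)(C)C)=C(/[O-])c2ccc(O[Si](C)(C)C(C)(C)C)c(Br)c2)cc1Br | intermediate
13 | tert-butyl (2Z)-3-[3-bromo-4-(TBS-oxy)phenyl]-2-[(S)-(TBS-oxy)(3,5-dibromo-4-methoxyphenyl)methyl]-3-(trifluoromethylsulfonyloxy)prop-2-enoate | COc1c(Br)cc([C@H](O[Si](C)(C)C(C)(C)C)/C(C(=O)OC(C)(C)C)=C(/OS(=O)(=O)C(F)(F)F)c2ccc(O[Si](C)(C)C(C)(C)C)c(Br)c2)cc1Br | intermediate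
14 | tert-butyl (2Z)-3,5-bis[3-bromo-4-(TBS-oxy)phenyl]-2-[(S)-(TBS-oxy)(3,5-dibromo-4-methoxyphenyl)methyl]pent-2-en-4-ynoate | COc1c(Br)cc([C@H](O[Si](C)(C)C(C)(C)C)/C(C(=O)OC(C)(C)C)=C(/C#Cc2ccc(O[Si](C)(C)C(C)(C)C)c(Br)c2)c2ccc(O[Si](C)(C)C(C)(C)C)c(Br)c2)cc1Br | intermediate
15 | trimethylsilyl ester of 16 | COc1c(Br)cc([C@H](O[Si](C)(C)C(C)(C)C)/C(C(=O)O[Si](C)(C)C)=C(/C#Cc2ccc(O[Si](C)(C)C(C)(C)C)c(Br)c2)c2ccc(O[Si](C)(C)C(C)(C)C)c(Br)c2)cc1Br | intermediate
16 | (2Z)-3,5-bis[3-bromo-4-(TBS-oxy)phenyl]-2-[(S)-(TBS-oxy)(3,5-dibromo-4-methoxyphenyl)methyl]pent-2-en-4-ynoic acid | COc1c(Br)cc([C@H](O[Si](C)(C)C(C)(C)C)/C(C(=O)O)=C(/C#Cc2ccc(O[Si](C)(C)C(C)(C)C)c(Br)c2)c2ccc(O[Si](C)(C)C(C)(C)C)c(Br)c2)cc1Br | intermediate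
17 | (5Z)-4-[3-bromo-4-(TBS-oxy)phenyl]-5-{[3-bromo-4-(TBS-oxy)phenyl]methylidene}-3-[(S)-(TBS-oxy)(3,5-dibromo-4-methoxyphenyl)methyl]furan-2(5H)-one | COc1c(Br)cc([C@H](O[Si](C)(C)C(C)(C)C)C2=C(c3ccc(O[Si](C)(C)C(C)(C)C)c(Br)c3)/C(=C/c3ccc(O[Si](C)(C)C(C)(C)C)c(Br)c3)OC2=O)cc1Br | intermediate
18 | (5Z)-4-(3-bromo-4-hydroxyphenyl)-5-[(3-bromo-4-hydroxyphenyl)methylidene]-3-[(S)-(3,5-dibromo-4-methoxyphenyl)(hydroxy)methyl]furan-2(5H)-one | COc1c(Br)cc([C@H](O)C2=C(c3ccc(O)c(Br)c3)/C(=C/c3ccc(O)c(Br)c3)OC2=O)cc1Br | target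

**Step count**
Total: 12 steps. Longest linear sequence: 10 steps (steps 3 to 12, from acid 4).

**Steps most likely to fail**

Step 11. Closure may go 6-endo, by attack at the aryl-bearing alkyne carbon that the para-silyloxy group makes more electrophilic, or oxyargentation may be slow at the congested tetrasubstituted enyne. The fallback moves ring closure into the coupling event. Triflate 13 is first freed of its tert-butyl group (TMSOTf, 2,6-lutidine, then buffer) to give (2Z)-3-[3-bromo-4-(TBS-oxy)phenyl]-2-[(S)-(TBS-oxy)(3,5-dibromo-4-methoxyphenyl)methyl]-3-(trifluoromethylsulfonyloxy)prop-2-enoic acid F1. F1 is then coupled with alkyne 3 under Pd(PPh3)4/CuI/Et3N in MeCN, where the carboxylate of the nascent enynoic acid adds 5-exo to the metal-bound alkyne in the same pot. This tandem Sonogashira coupling–lactonisation is known for (Z)-3-halopropenoic acids. The fallback leaves the route at 13 and returns at 17.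

Step 8. Chelation control may be lost, giving an E/Z mixture because the branched α-substituent resists the aryl-cis arrangement, or the enolate may expel silanolate. The fallback sets the geometry by anti addition across an ynoate. Alkyne 3 is carboxylated (LiN(SiMe3)2, Boc2O) to tert-butyl 3-[3-bromo-4-(TBS-oxy)phenyl]prop-2-ynoate F2. Iodide-triggered conjugate addition–aldol of F2 with 3,5-dibromo-4-methoxybenzaldehyde F3 (TMSI, chiral oxazaborolidinium triflimide, −78 °C) should give tert-butyl (2Z)-3-[3-bromo-4-(TBS-oxy)phenyl]-2-[(S)-(3,5-dibromo-4-methoxyphenyl)(hydroxy)methyl]-3-iodoprop-2-enoate F4, with iodide and aldehyde entering trans as in hydroiodination of arylpropiolates. Silylation (TBSCl, imidazole) gives tert-butyl (2Z)-3-[3-bromo-4-(TBS-oxy)phenyl]-2-[(S)-(TBS-oxy)(3,5-dibromo-4-methoxyphenyl)methyl]-3-iodoprop-2-enoate F5, and Sonogashira coupling of F5 with 3 returns to the route at 14. This three-component coupling is documented for β-unsubstituted propiolates, so the ee on the 3-aryl ynoate would have to be checked; oxidation and CBS reduction of the carbinol is the reserve.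

Step 9. The congested triflate may couple slowly, so that insertion into aryl C–Br bonds or oxidative dimerisation of 3 competes. The fallback delivers the alkyne as a zinc acetylide. Alkyne 3 is deprotonated (LiN(SiMe3)2) and transmetalated with ZnCl2 to chloro{[3-bromo-4-(TBS-oxy)phenyl]ethynyl}zinc F6. F6 then undergoes copper- and amine-free Negishi coupling with 13 (Pd(PPh3)4, THF, rt). The fallback runs from 3 and 13 back to 14.

**Further compounds**
F1 | step 11 | (2Z)-3-[3-bromo-4-(TBS-oxy)phenyl]-2-[(S)-(TBS-oxy)(3,5-dibromo-4-methoxyphenyl)methyl]-3-(trifluoromethylsulfonyloxy)prop-2-enoic acid | COc1c(Br)cc([C@H](O[Si](C)(C)C(C)(C)C)/C(C(=O)O)=C(/OS(=O)(=O)C(F)(F)F)c2ccc(O[Si](C)(C)C(C)(C)C)c(Br)c2)cc1Br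
F2 | step 8 | tert-butyl 3-[3-bromo-4-(TBS-oxy)phenyl]prop-2-ynoate | CC(C)(C)OC(=O)C#Cc1ccc(O[Si](C)(C)C(C)(C)C)c(Br)c1
F3 | step 8 | 3,5-dibromo-4-methoxybenzaldehyde | COc1c(Br)cc(C=O)cc1Br
F4 | step 8 | tert-butyl (2Z)-3-[3-bromo-4-(TBS-oxy)phenyl]-2-[(S)-(3,5-dibromo-4-methoxyphenyl)(hydroxy)methyl]-3-iodoprop-2-enoate | COc1c(Br)cc([C@H](O)/C(C(=O)OC(C)(C)C)=C(/I)c2ccc(O[Si](C)(C)C(C)(C)C)c(Br)c2)cc1Br
F5 | step 8 | tert-butyl (2Z)-3-[3-bromo-4-(TBS-oxy)phenyl]-2-[(S)-(TBS-oxy)(3,5-dibromo-4-methoxyphenyl)methyl]-3-iodoprop-2-enoate | COc1c(Br)cc([C@H](O[Si](C)(C)C(C)(C)C)/C(C(=O)OC(C)(C)C)=C(/I)c2ccc(O[Si](C)(C)C(C)(C)C)c(Br)c2)cc1Br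
F6 | step 9 | chloro{[3-bromo-4-(TBS-oxy)phenyl]ethynyl}zinc | Cl[Zn]C#Cc1ccc(O[Si](C)(C)C(C)(C)C)c(Br)c1
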